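## The problem

1. 6,8-Diprenyleriodictyol 18 is a 2-arylchroman-4-one. Benzo ring A (C4a, C5–C8, C8a) is fused to the dihydropyranone ring C (O1, C2, C3, C4), and the catechol ring B sits on C2. Neither ring is hard to close as such.
2. Ring A is hexasubstituted. Three oxygens (O1 on C8a, 5-OH, 7-OH) alternate with three carbon substituents (C4 on C4a, prenyl on C6 and on C8). Direct alkylation of a phloroglucinol anion does not distinguish carbon from oxygen, or mono- from di- and geminal alkylation.
3. The only stereocentre, C2 (S), is benzylic, carries O1 and lies β to the C4 carbonyl. No second stereocentre can guide or guard it. Base or heat erase it by retro-oxa-Michael opening of O1–C2, more easily once the 7-OH and the 4'-OH (para to C2) are free.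
4. The two trisubstituted alkenes sit ortho to phenols and close to dimethylchromans in acid. They do not survive hydrogenolysis, and the catechol is oxidised in basic air, so acid, base and hydrogen are all restricted at the end.
5. The hardest point is therefore an incompatibility: the force needed to load ring A is what C2 cannot stand. All forceful chemistry must be finished on an achiral compound, and C2 must be made late by a bond that does not re-open.
6. The feature that allows this lies in ring A. C6 is para to C8a (O1), C8 is para to C5 (5-OH), and these two oxygens flank the acyl-bearing C4a. With O1–C2 undone, ring A has a local mirror plane through C4a and C7.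
7. Two prenyl groups parked on these two oxygens are then equivalent. Each has its destination para to itself, one Claisen and one Cope shift away, and the two allyl inversions restore the linear prenyl. Either phenol set free closes the same ring C.

## Retrosynthesis

**18 ⇒ 17.** Only the four O–Si bonds of 17 are cut in the last step.
- Silyl ethers are preferred to acetals (acid, chroman formation), benzyl ethers (hydrogenolysis, loss of the alkenes) and esters (base, opening of O1–C2). Aryl silyl ethers fall to bifluoride just below neutrality.
- 17 is no simpler than 18, but it is the form in which C2 can be made and handled.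
- The forward reaction must never let a free phenoxide build up.

**17 ⇒ 11 + 16.** The C2–C1' bond is cut.
- The neighbouring O1–C2 cut leads to a reversible C–O conjugate addition, whereas a C–C conjugate addition does not revert. The C2–C3 cut leads to an open chain that again needs the O1–C2 closure.
- The cut removes ring B and the stereocentre together. 11 is flat and achiral with nothing to scramble, and 16 is a simple arene.
- The forward reaction must deliver the aryl group to the Re face of C2 under catalyst control, near room temperature and without added base.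

**11 ⇒ 10.** The O5–Si bond is cut.
- The free 5-OH/C4=O pair of 10 is an acetylacetonate-like chelator for rhodium and has to be masked for one step.
- The mask leaves in the same final operation as the others.

**10 ⇒ 6 (key step).** Three bonds are cut at once: C6–CH2, C8–CH2 and O1–C2.
- The prenyl groups go back to the oxygens para to them, and ring C opens to an enaminone.
- Cutting the C–prenyl bonds to an allylic electrophile would bring back the ambident-anion problem. In 6 each group is tethered to its oxygen and can only travel round the ring.
- 6 has one ring, no free OH and a mirror plane. It is made by two O-alkylations and one condensation.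
- The forward reaction must prefer the para (Claisen–Cope) exit over ortho enolisation via 7, 8 and 9, and must then close the pyranone.

**6 ⇒ 4 + 5.** The future C2–C3 bond is cut.
- 5 brings C2 at the formate oxidation level, already carrying the leaving group for the later ring closure.
- 4 has no free hydroxyl, so neither O-methylation nor early cyclisation can occur.

**4 ⇒ 2 + 3, and 2 ⇒ 1.** The two O–CH2 bonds and the O7–Si bond are cut.
- In 1 the 4-OH is the only hydroxyl not hydrogen-bonded to the acetyl group, so it is masked first while C6 and C8 are still unsubstituted and the site is unhindered.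
- The forward etherification must be strictly O-selective.

**16 ⇒ 13 ⇒ 12.** The C–B bond and two O–Si bonds are cut, which leads to commercial 12. The forward steps are silylation and halogen–metal exchange/borylation via 14 and 15.

## Roads not taken

**Alternative 1:** the most obvious cut, O1–C2 together with C2–C3.
- *Route:* 1 would be C-alkylated twice to 2,4,6-trihydroxy-3,5-diprenylacetophenone A1, partly protected as acetals, and taken by Claisen–Schmidt condensation to the 2'-hydroxychalcone A2.
- *Forward key step:* an enantioselective intramolecular oxa-Michael addition under a bifunctional catalyst.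
- *Why the chosen plan is better:*
  - This route is shorter on paper.
  - A1 comes from an ambident anion, so O- versus C-alkylation and mono, di and geminal products all compete.
  - The ring closure is reversible under the catalysts that promote it, so the enantiomeric purity is only kinetic.
  - An unactivated enone gives the catalyst little to hold. An activating ester at C3 would add an acylation and an acidic, hot decarboxylation next to o-prenylphenol units.
  - Acetal removal then still needs acid.
  - The chosen plan makes C2 by an irreversible C–C bond and follows it with one near-neutral step.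

**Alternative 2:** cut C6–CH2 and C8–CH2 last.
- *Route:* (2S)-eriodictyol tetrakis(tert-butyldimethylsilyl) ether A3 would be made first and iodinated to the 6,8-diiodide A4.
- *Forward key step:* a two-fold palladium-catalysed coupling with a prenyl-metal reagent.
- *Why the chosen plan is better:*
  - The stereocentre would have to be set early and then carried through an electrophilic halogenation and two couplings at di-ortho-substituted carbons at elevated temperature. Heat and basic additives open O1–C2.
  - The α/γ selectivity of the allyl-metal has to be right twice.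
  - The mild variants need stoichiometric tin.
  - In the chosen plan both prenyl groups are in place before any stereocentre exists.

**Alternative 3:** no skeletal cut at C2, but a stereoconvergent reduction (retrosynthetic cut of the C4–H bond of a carbinol).
- *Route:* the racemic flavanone A5, formed from A2, would racemise through ring opening.
- *Forward key step:* a chiral transfer-hydrogenation catalyst would reduce only the 2S form to the cis-(2S,4S)-flavan-4-ol A6, which is then re-oxidised.
- *Why the chosen plan is better:*
  - With O5 protected, the ring-opened enone is a sizeable part of the equilibrium and is itself reduced at C=C.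
  - With O5 free, the product is an o-hydroxybenzylic alcohol that ionises to an o-quinone methide and is reduced further.
  - The phloroglucinol-type 4-ol is acid-labile in either case.
  - The detour costs a reduction and an oxidation for one stereocentre.

Key step: step 4

Assumption: the sense of induction in step 8 is taken from the quadrant model for six-membered cyclic enones. There (S)-biaryl bisphosphines give the product that corresponds spatially to Re-face attack at C2 of 11. If a first run shows the opposite sense, the (R)-ligand is used and nothing else changes.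

## Steps

Step 1
Reactants: 1 2,4,6-trihydroxyacetophenone
Product: 2 1-[2,6-dihydroxy-4-(triisopropylsilyloxy)phenyl]ethanone
Conditions: TIPSCl (1.05 equiv), imidazole, DMF, 0 °C
Reagents that add atoms: triisopropylsilyl chloride, CC(C)[Si](Cl)(C(C)C)C(C)C
Why: Phenol silylation; the 4-OH is the only hydroxyl not hydrogen-bonded to the acetyl C=O and is the least hindered, so one equivalent of a bulky chlorosilane should go there. TIPS is chosen because it must later survive amines and about 200 °C.

Step 2
Reactants: 2 1-[2,6-dihydroxy-4-(triisopropylsilyloxy)phenyl]ethanone; 3 3-methylbut-2-en-1-ol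
Product: 4 1-[2,6-bis(3-methylbut-2-enyloxy)-4-(triisopropylsilyloxy)phenyl]ethanone
Conditions: 3 (2.5 equiv), PPh3, DIAD, THF, 0 °C to rt
Reagents that add atoms: none
Why: Two-fold Mitsunobu etherification; the phenol oxygen attacks the CH2 of the alkoxyphosphonium ion (SN2), so no free ambident phenoxide is present and C-alkylation and silyl scrambling are avoided. Chelated o-acylphenols are known substrates for this etherification with prenol.

Step 3
Reactants: 4 1-[2,6-bis(3-methylbut-2-enyloxy)-4-(triisopropylsilyloxy)phenyl]ethanone; 5 N,N-dimethylformamide dimethyl acetal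
Product: 6 (E)-3-(dimethylamino)-1-[2,6-bis(3-methylbut-2-enyloxy)-4-(triisopropylsilyloxy)phenyl]prop-2-en-1-one
Conditions: 5 (4 equiv), toluene, 110 °C
Reagents that add atoms: none
Why: Aminomethylenation of a methyl ketone with an amide acetal, known for 2,4,6-trialkoxyacetophenones; the push–pull alkene forms as the E isomer. With no free OH there is neither O-methylation nor early ring closure, and the temperature is below the onset of the prenyl ether rearrangement.

Step 4
Reactants: 6 (E)-3-(dimethylamino)-1-[2,6-bis(3-methylbut-2-enyloxy)-4-(triisopropylsilyloxy)phenyl]prop-2-en-1-one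
Product: 10 5-hydroxy-6,8-bis(3-methylbut-2-enyl)-7-(triisopropylsilyloxy)-4H-chromen-4-one, via ortho-dienone 7 (not isolated), via mono-relayed phenol 8 (not isolated), via resorcinol enaminone 9 (not isolated)
Conditions: PhNEt2 (0.05 M), 205 °C, Ar sweep; then AcOH, 60 °C
Reagents that add atoms: none
Why: Each aryl prenyl ether undergoes an aromatic Claisen shift to an ortho carbon (6 to 7), and the 1,1-dimethylallyl dienone, squeezed between the C=O and the OTIPS-bearing carbon, passes the group on by a Cope shift to the carbon para to the original oxygen, where tautomerisation restores the arene (8); two [3,3] inversions give back the linear prenyl group. The closest known reaction type is the thermal para-Claisen–Cope rearrangement of 2-prenyloxy-4,6-dialkoxyacetophenones and of 5-O-prenylflavonoids, run here twice on one ring. In the second relay both ortho carbons are substituted, so no enolisation can intercept the dienone and the only exit is the remaining CH carbon (9). Ring C closes by 6-endo-trig conjugate addition of a freed phenol oxygen to the enaminone β-carbon (future C2) followed by loss of dimethylamine, the standard addition–elimination closure of o-hydroxyaryl enaminones; the argon sweep removes the amine and acetic acid converts any open material. No lasting stereocentre is formed, since the sp3 carbon of 7 is lost on rearomatisation. Two selectivities are needed, para over ortho in the first relay and a single constitution on ring closure: the first is favoured by the steric load at the ortho carbon and by dilution in an aprotic medium (the Cope shift is unimolecular, enolisation is not), the second is guaranteed because the mirror plane through future C4a and C7 makes both ethers, both destinations and both phenols equivalent. Whether the pyranone closes before or after the second relay is immaterial, because both orders converge on 10.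

Step 5
Reactants: 10 5-hydroxy-6,8-bis(3-methylbut-2-enyl)-7-(triisopropylsilyloxy)-4H-chromen-4-one
Product: 11 5-(tert-butyldimethylsilyloxy)-6,8-bis(3-methylbut-2-enyl)-7-(triisopropylsilyloxy)-4H-chromen-4-one
Conditions: TBSOTf, 2,6-lutidine, CH2Cl2, 0 °C to rt
Reagents that add atoms: tert-butyldimethylsilyl trifluoromethanesulfonate, CC(C)(C)[Si](C)(C)OS(=O)(=O)C(F)(F)F
Why: Silylation of a chelated phenol needs the silyl triflate; lutidine keeps the medium free of acid, so the prenyl groups are safe. The mask is needed because the 5-OH/C4=O pair would bind rhodium like acetylacetonate and slow transmetalation in step 8.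

Step 6
Reactants: 12 4-bromobenzene-1,2-diol
Product: 13 4-bromo-1,2-bis(tert-butyldimethylsilyloxy)benzene
Conditions: TBSCl (2.3 equiv), imidazole, DMF, rt
Reagents that add atoms: tert-butyldimethylsilyl chloride, CC(C)(C)[Si](C)(C)Cl
Why: Routine bis-silylation of a catechol; it removes the acidic protons and the oxidation sensitivity before metalation.

Step 7
Reactants: 13 4-bromo-1,2-bis(tert-butyldimethylsilyloxy)benzene
Product: 16 [3,4-bis(tert-butyldimethylsilyloxy)phenyl]boronic acid, via aryllithium 14 (not isolated), via lithium triisopropoxyborate 15 (not isolated)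
Conditions: n-BuLi, THF, −78 °C; B(OiPr)3, −78 °C to rt; 1 M HCl, 0 °C
Reagents that add atoms: triisopropyl borate, CC(C)OB(OC(C)C)OC(C)C; water, O
Why: Bromine–lithium exchange, trapping with a borate ester and hydrolysis. The carbanion is meta and para to the silyloxy groups, so no O-to-C silyl shift is within reach, and brief cold acid leaves aryl TBS ethers intact.

Step 8
Reactants: 11 5-(tert-butyldimethylsilyloxy)-6,8-bis(3-methylbut-2-enyl)-7-(triisopropylsilyloxy)-4H-chromen-4-one; 16 [3,4-bis(tert-butyldimethylsilyloxy)phenyl]boronic acid
Product: 17 (2S)-5-(tert-butyldimethylsilyloxy)-2-[3,4-bis(tert-butyldimethylsilyloxy)phenyl]-6,8-bis(3-methylbut-2-enyl)-7-(triisopropylsilyloxy)chroman-4-one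
Conditions: [Rh(OH)(cod)]2 (2 mol %), (S)-MeO-F12-BIPHEP [(S)-6,6'-dimethoxy-2,2'-bis{bis(3,4,5-trifluorophenyl)phosphino}biphenyl] (4.4 mol %), 16 (1.5 equiv), CH2Cl2–H2O 10:1, 30 °C
Reagents that add atoms: none
Why: Rhodium(I)-catalysed asymmetric 1,4-addition of an arylboronic acid (Hayashi–Miyaura reaction), a reaction type known for 4-chromones including 5,7-dioxygenated ones: transmetalation gives aryl–Rh, C2=C3 inserts, and water protonates the oxa-π-allyl rhodium. C2 is set by the ligand alone, whose open quadrant presents the Re face of C2 to the aryl group and so gives 2S. The electron-poor phosphine allows work near room temperature without added base, so the β-aryloxy enolate should be protonated before it can expel O1; unactivated trisubstituted alkenes do not insert.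

Step 9
Reactants: 17 (2S)-5-(tert-butyldimethylsilyloxy)-2-[3,4-bis(tert-butyldimethylsilyloxy)phenyl]-6,8-bis(3-methylbut-2-enyl)-7-(triisopropylsilyloxy)chroman-4-one
Product: 18 (2S)-2-(3,4-dihydroxyphenyl)-5,7-dihydroxy-6,8-bis(3-methylbut-2-enyl)chroman-4-one (6,8-diprenyleriodictyol)
Conditions: KHF2 (excess), MeOH–THF, rt, Ar
Reagents that add atoms: none
Why: Bifluoride cleavage of aryl silyl ethers; each Si–O bond is exchanged for Si–F and the proton comes from HF2−, so phenols and not phenoxides are released and the medium stays slightly acidic. This should leave O1–C2 closed (C2 untouched) and is too weak an acid to protonate the prenyl alkenes; argon protects the catechol.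

## Compound list

1 | 2,4,6-trihydroxyacetophenone | CC(=O)c1c(O)cc(O)cc1O | starting material
2 | 1-[2,6-dihydroxy-4-(triisopropylsilyloxy)phenyl]ethanone | CC(=O)c1c(O)cc(O[Si](C(C)C)(C(C)C)C(C)C)cc1O | intermediate
3 | 3-methylbut-2-en-1-ol (prenol) | CC(C)=CCO | starting material
4 | 1-[2,6-bis(3-methylbut-2-enyloxy)-4-(triisopropylsilyloxy)phenyl]ethanone | CC(=O)c1c(OCC=C(C)C)cc(O[Si](C(C)C)(C(C)C)C(C)C)cc1OCC=C(C)C | intermediate
5 | N,N-dimethylformamide dimethyl acetal | COC(OC)N(C)C | starting material
6 | (E)-3-(dimethylamino)-1-[2,6-bis(3-methylbut-2-enyloxy)-4-(triisopropylsilyloxy)phenyl]prop-2-en-1-one | CN(C)/C=C/C(=O)c1c(OCC=C(C)C)cc(O[Si](C(C)C)(C(C)C)C(C)C)cc1OCC=C(C)C | intermediate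
7 | ortho-dienone (not isolated, racemic at C6): 2-[(E)-3-(dimethylamino)acryloyl]-3-(3-methylbut-2-enyloxy)-6-(2-methylbut-3-en-2-yl)-5-(triisopropylsilyloxy)cyclohexa-2,4-dien-1-one | O=C1C(C(C)(C)C=C)C(O[Si](C(C)C)(C(C)C)C(C)C)=CC(OCC=C(C)C)=C1C(=O)/C=C/N(C)C | intermediate
8 | mono-relayed phenol (not isolated): (E)-3-(dimethylamino)-1-[2-hydroxy-5-(3-methylbut-2-enyl)-6-(3-methylbut-2-enyloxy)-4-(triisopropylsilyloxy)phenyl]prop-2-en-1-one | CN(C)/C=C/C(=O)c1c(O)cc(O[Si](C(C)C)(C(C)C)C(C)C)c(CC=C(C)C)c1OCC=C(C)C | intermediate
9 | resorcinol enaminone (not isolated): (E)-3-(dimethylamino)-1-[2,6-dihydroxy-3,5-bis(3-methylbut-2-enyl)-4-(triisopropylsilyloxy)phenyl]prop-2-en-1-one | CN(C)/C=C/C(=O)c1c(O)c(CC=C(C)C)c(O[Si](C(C)C)(C(C)C)C(C)C)c(CC=C(C)C)c1O | intermediate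
10 | 5-hydroxy-6,8-bis(3-methylbut-2-enyl)-7-(triisopropylsilyloxy)-4H-chromen-4-one | O=c1ccoc2c(CC=C(C)C)c(O[Si](C(C)C)(C(C)C)C(C)C)c(CC=C(C)C)c(O)c12 | intermediate
11 | 5-(tert-butyldimethylsilyloxy)-6,8-bis(3-methylbut-2-enyl)-7-(triisopropylsilyloxy)-4H-chromen-4-one | O=c1ccoc2c(CC=C(C)C)c(O[Si](C(C)C)(C(C)C)C(C)C)c(CC=C(C)C)c(O[Si](C)(C)C(C)(C)C)c12 | intermediate
12 | 4-bromobenzene-1,2-diol | Oc1ccc(Br)cc1O | starting material
13 | 4-bromo-1,2-bis(tert-butyldimethylsilyloxy)benzene | CC(C)(C)[Si](C)(C)Oc1ccc(Br)cc1O[Si](C)(C)C(C)(C)C | intermediate
14 | [3,4-bis(tert-butyldimethylsilyloxy)phenyl]lithium (not isolated) | [Li]c1ccc(O[Si](C)(C)C(C)(C)C)c(O[Si](C)(C)C(C)(C)C)c1 | intermediate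
15 | lithium [3,4-bis(tert-butyldimethylsilyloxy)phenyl]triisopropoxyborate (not isolated) | [Li+].CC(C)O[B-](OC(C)C)(OC(C)C)c1ccc(O[Si](C)(C)C(C)(C)C)c(O[Si](C)(C)C(C)(C)C)c1 | intermediate
16 | [3,4-bis(tert-butyldimethylsilyloxy)phenyl]boronic acid | OB(O)c1ccc(O[Si](C)(C)C(C)(C)C)c(O[Si](C)(C)C(C)(C)C)c1 | intermediate
17 | (2S)-5-(tert-butyldimethylsilyloxy)-2-[3,4-bis(tert-butyldimethylsilyloxy)phenyl]-6,8-bis(3-methylbut-2-enyl)-7-(triisopropylsilyloxy)chroman-4-one | CC(C)=CCc1c(O[Si](C(C)C)(C(C)C)C(C)C)c(CC=C(C)C)c2c(c1O[Si](C)(C)C(C)(C)C)C(=O)C[C@@H](c1ccc(O[Si](C)(C)C(C)(C)C)c(O[Si](C)(C)C(C)(C)C)c1)O2 | intermediate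
18 | (2S)-6,8-diprenyleriodictyol | CC(C)=CCc1c(O)c(CC=C(C)C)c2c(c1O)C(=O)C[C@@H](c1ccc(O)c(O)c1)O2 | target

## Step count and least certain steps

Total step count: 9. The longest linear sequence is 7 steps from 1 (steps 1, 2, 3, 4, 5, 8, 9). The ring-B branch (steps 6 and 7) joins at step 8.

**Step 4 (key step).**
- *What may go wrong:* The most likely failure is in the first relay. Proton transfer in the ortho-dienone may overtake the Cope shift, which would fix the inverted 1,1-dimethylallyl group next to the oxygen it came from and misdirect the second ether. Lesser risks are thermal loss of a prenyl group as the diene and amine-induced loss of the silyl group at 205 °C.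
- *Fallback:* it replaces the prenyl relay by allyl groups, for which the ortho and para paths give the same substituent, and builds the trisubstituted alkenes afterwards.
  - It sets out from 2. Two-fold Mitsunobu etherification with allyl alcohol should give 1-[2,6-bis(allyloxy)-4-(triisopropylsilyloxy)phenyl]ethanone F1.
  - Heating in PhNEt2 should give, by double Claisen rearrangement, 1-[3,5-diallyl-2,6-dihydroxy-4-(triisopropylsilyloxy)phenyl]ethanone F2.
  - Two-fold cross-metathesis with 2-methylbut-2-ene (second-generation ruthenium carbene catalyst) should give 1-[2,6-dihydroxy-3,5-bis(3-methylbut-2-enyl)-4-(triisopropylsilyloxy)phenyl]ethanone F3.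
  - Condensation of F3 with 5 comes back to the route at 9, which acetic acid closes to 10.

**Step 8.**
- *What may go wrong:* Three oxygen donors lower the electrophilicity of C2, so insertion may be slower than protodeboronation. If the rhodium enolate expels O1 before protonation, unselective re-closure would erode the enantiomeric purity. A further risk is 1,2-addition to the product ketone.
- *Fallback:* it gives up asymmetric C–C bond formation for resolution.
  - From 11 and 16, arylation with the more reactive phosphine-free [Rh(OH)(cod)]2 should give the racemic 5-(tert-butyldimethylsilyloxy)-2-[3,4-bis(tert-butyldimethylsilyloxy)phenyl]-6,8-bis(3-methylbut-2-enyl)-7-(triisopropylsilyloxy)chroman-4-one F4.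
  - Kinetic resolution follows by asymmetric transfer hydrogenation with RuCl[(R,R)-TsDPEN](p-cymene) and HCO2H–Et3N. This should reduce the 2R enantiomer to the cis-(2R,4R)-configured flavan-4-ol F5 and leave the 2S ketone.
  - The fallback rejoins the route at 17, at the cost of half the material.

**Step 9.**
- *What may go wrong:* Cleavage at the two flanked positions (O5 between C4=O and the C6 prenyl, O7 between two prenyl groups) may lag. This would invite more basic fluoride, under which phenoxide formation at O7 and O4' opens O1–C2 and racemises C2.
- *Fallback:* it never releases a phenoxide.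
  - From 17, CsF in the presence of Ac2O (MeCN, 0 °C) should trap each aryloxide at once and give (2S)-2-(3,4-diacetoxyphenyl)-5,7-diacetoxy-6,8-bis(3-methylbut-2-enyl)chroman-4-one F6.
  - F6 is then deacetylated by acid-catalysed methanolysis (catalytic AcCl in MeOH, 0 °C to rt). Under these conditions flavanones hold their configuration.
  - This comes back to the route at 18.

**Step 2.**
- *What may go wrong:* The second etherification may stall, because the last hydroxyl is held in a hydrogen bond to the carbonyl next to a twisted acetyl group. The activated alcohol may then be consumed by the hydrazide anion instead.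
- *Fallback:* it leaves the redox condensation for a Williamson etherification. From 2, prenyl bromide and Cs2CO3 in DMF are used, where deprotonation itself breaks the hydrogen bond. It comes back to the route at 4 and makes no new compound (F0). The price is some competition from alkylation on carbon.

## Further compounds

F0 | step 2 | none | none
F1 | step 4 | 1-[2,6-bis(allyloxy)-4-(triisopropylsilyloxy)phenyl]ethanone | CC(=O)c1c(OCC=C)cc(O[Si](C(C)C)(C(C)C)C(C)C)cc1OCC=C
F2 | step 4 | 1-[3,5-diallyl-2,6-dihydroxy-4-(triisopropylsilyloxy)phenyl]ethanone | CC(=O)c1c(O)c(CC=C)c(O[Si](C(C)C)(C(C)C)C(C)C)c(CC=C)c1O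
F3 | step 4 | 1-[2,6-dihydroxy-3,5-bis(3-methylbut-2-enyl)-4-(triisopropylsilyloxy)phenyl]ethanone | CC(=O)c1c(O)c(CC=C(C)C)c(O[Si](C(C)C)(C(C)C)C(C)C)c(CC=C(C)C)c1O
F4 | step 8 | racemic 5-(tert-butyldimethylsilyloxy)-2-[3,4-bis(tert-butyldimethylsilyloxy)phenyl]-6,8-bis(3-methylbut-2-enyl)-7-(triisopropylsilyloxy)chroman-4-one | CC(C)=CCc1c(O[Si](C(C)C)(C(C)C)C(C)C)c(CC=C(C)C)c2c(c1O[Si](C)(C)C(C)(C)C)C(=O)CC(c1ccc(O[Si](C)(C)C(C)(C)C)c(O[Si](C)(C)C(C)(C)C)c1)O2
F5 | step 8 | (2R,4R)-5-(tert-butyldimethylsilyloxy)-2-[3,4-bis(tert-butyldimethylsilyloxy)phenyl]-6,8-bis(3-methylbut-2-enyl)-7-(triisopropylsilyloxy)chroman-4-ol | CC(C)=CCc1c(O[Si](C(C)C)(C(C)C)C(C)C)c(CC=C(C)C)c2c(c1O[Si](C)(C)C(C)(C)C)[C@H](O)C[C@H](c1ccc(O[Si](C)(C)C(C)(C)C)c(O[Si](C)(C)C(C)(C)C)c1)O2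
F6 | step 9 | (2S)-2-(3,4-diacetoxyphenyl)-5,7-diacetoxy-6,8-bis(3-methylbut-2-enyl)chroman-4-one | CC(C)=CCc1c(OC(C)=O)c(CC=C(C)C)c2c(c1OC(C)=O)C(=O)C[C@@H](c1ccc(OC(C)=O)c(OC(C)=O)c1)O2
A1 | alternative 1 | 2,4,6-trihydroxy-3,5-bis(3-methylbut-2-enyl)acetophenone | CC(=O)c1c(O)c(CC=C(C)C)c(O)c(CC=C(C)C)c1O
A2 | alternative 1 | (E)-1-[2-hydroxy-4,6-bis(methoxymethoxy)-3,5-bis(3-methylbut-2-enyl)phenyl]-3-[3,4-bis(methoxymethoxy)phenyl]prop-2-en-1-one | COCOc1ccc(/C=C/C(=O)c2c(O)c(CC=C(C)C)c(OCOC)c(CC=C(C)C)c2OCOC)cc1OCOC
A3 | alternative 2 | (2S)-5,7-bis(tert-butyldimethylsilyloxy)-2-[3,4-bis(tert-butyldimethylsilyloxy)phenyl]chroman-4-one | O=C1C[C@@H](c2ccc(O[Si](C)(C)C(C)(C)C)c(O[Si](C)(C)C(C)(C)C)c2)Oc2cc(O[Si](C)(C)C(C)(C)C)cc(O[Si](C)(C)C(C)(C)C)c12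
A4 | alternative 2 | (2S)-5,7-bis(tert-butyldimethylsilyloxy)-2-[3,4-bis(tert-butyldimethylsilyloxy)phenyl]-6,8-diiodochroman-4-one | O=C1C[C@@H](c2ccc(O[Si](C)(C)C(C)(C)C)c(O[Si](C)(C)C(C)(C)C)c2)Oc2c(I)c(O[Si](C)(C)C(C)(C)C)c(I)c(O[Si](C)(C)C(C)(C)C)c12
A5 | alternative 3 | racemic 5,7-bis(methoxymethoxy)-2-[3,4-bis(methoxymethoxy)phenyl]-6,8-bis(3-methylbut-2-enyl)chroman-4-one | COCOc1ccc(C2CC(=O)c3c(OCOC)c(CC=C(C)C)c(OCOC)c(CC=C(C)C)c3O2)cc1OCOC
A6 | alternative 3 | (2S,4S)-5,7-bis(methoxymethoxy)-2-[3,4-bis(methoxymethoxy)phenyl]-6,8-bis(3-methylbut-2-enyl)chroman-4-ol | CC(C)=CCc1c(OCOC)c(CC=C(C)C)c2c(c1OCOC)[C@@H](O)C[C@@H](c1ccc(OCOC)c(OCOC)c1)O2
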